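**Retrosynthetic overview**
- The styryl C–C bond is cut by a Heck disconnection into 8-iodo-7-methoxycoumarin and a 6-vinylcyclohexene carrying the other coumarin.
- The vinyl group and the quaternary methyl go back to a 2-aryl-4-methylcyclohex-3-ene-1-carbaldehyde (methylenation; enolate methylation anti to the aryl group).
- The cyclohexene ring (C1–C6 bond) comes from a light-driven radical-cation Claisen ring contraction of a 2-styryl-3,4-dihydro-2H-pyran, which passes the chirality of a C–O centre on to C1.
- The dihydropyran comes from (R)-linalool (ozonolysis, alkyne homologation, cycloisomerisation) and a Heck reaction with 6-bromo-7-methoxycoumarin.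
- Ring order: pyranone ring of the 6-bromocoumarin (the other coumarin is bought as umbelliferone), then the temporary dihydropyran ring, then the cyclohexene ring.

Assumption: natural (R)-(−)-linalool of at least 97% ee is used (its ee fixes that of the product); target ring numbering is C1 (CH–aryl), C2=C3(Me), C4, C5, C6 (quaternary).

**Step 1**
Reactants: 1 (R)-(−)-linalool, (3R)-3,7-dimethylocta-1,6-dien-3-ol
Product: 3 (5R)-5-ethenyl-5-methyloxolan-2-ol (lactol; both anomers), via hydroxy aldehyde 2 (not isolated)
Conditions: O3 (1.0 equiv, Sudan Red 7B end point), CH2Cl2/MeOH 4:1, −78 °C; then Me2S, −78 °C → rt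
Reagents that add atoms: ozone, O=[O+][O-]
Why: Ozonolysis with reductive work-up cleaves the electron-rich trisubstituted alkene much faster than the vinyl group, and the γ-hydroxy aldehyde 2 closes to lactol 3; the carbinol stereocentre of 1 is untouched.

**Step 2**
Reactants: 3 (5R)-5-ethenyl-5-methyloxolan-2-ol
Product: 4 (3R)-3-methylhept-1-en-6-yn-3-ol
Conditions: MeC(O)C(N2)P(O)(OMe)2 (1.5 equiv), K2CO3 (2.5 equiv), MeOH, 0 °C → rt
Reagents that add atoms: dimethyl (1-diazo-2-oxopropyl)phosphonate, CC(=O)C(=[N+]=[N-])P(=O)(OC)OC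
Why: Seyferth–Gilbert homologation with the Ohira–Bestmann reagent acts on the open aldehyde tautomer 2 of the lactol and adds the one carbon that becomes the enol ether CH; the stereocentre is not involved.

**Step 3**
Reactants: 4 (3R)-3-methylhept-1-en-6-yn-3-ol
Product: 5 (2R)-2-ethenyl-2-methyl-3,4-dihydro-2H-pyran
Conditions: [Rh(cod)Cl]2 (2.5 mol %), P(4-FC6H4)3 (30 mol %), DMF, 85 °C
Reagents that add atoms: none
Why: Endo-selective alkynol cycloisomerisation: the vinylidene complex formed from [Rh(cod)Cl]2 and the terminal alkyne is attacked at its α-carbon by the tertiary hydroxyl, giving the six-membered cyclic enol ether with the stereocentre unchanged.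

**Step 4**
Reactants: 6 5-bromo-2-hydroxy-4-methoxybenzaldehyde
Product: 7 6-bromo-7-methoxy-2H-chromen-2-one (6-bromo-7-methoxycoumarin)
Conditions: Ph3P=CHCO2Et (1.2 equiv), PhNEt2, 210 °C
Reagents that add atoms: ethyl (triphenylphosphoranylidene)acetate, CCOC(=O)C=P(c1ccccc1)(c1ccccc1)c1ccccc1
Why: Wittig olefination of the salicylaldehyde followed by thermal E/Z isomerisation and lactonisation (Wittig coumarin synthesis) builds the pyranone ring with bromine already at C6.

**Step 5**
Reactants: 5 (2R)-2-ethenyl-2-methyl-3,4-dihydro-2H-pyran (1.5 equiv); 7 6-bromo-7-methoxycoumarin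
Product: 8 7-methoxy-6-{(E)-2-[(2R)-2-methyl-3,4-dihydro-2H-pyran-2-yl]ethenyl}-2H-chromen-2-one
Conditions: Pd2(dba)3 (2.5 mol %), [HP(t-Bu)3]BF4 (10 mol %), K2CO3, DMF, 80 °C
Reagents that add atoms: none
Why: Mizoroki–Heck reaction: Ar–Pd–Br adds to the terminal vinyl carbon (the cyclic enol ether is far less reactive under neutral conditions) and, with a quaternary allylic carbon, β-hydride elimination can only give the E-styrene; the stereocentre is untouched.

**Step 6**
Reactants: 8 7-methoxy-6-{(E)-2-[(2R)-2-methyl-3,4-dihydro-2H-pyran-2-yl]ethenyl}-2H-chromen-2-one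
Product: 9 (1S,2R)-2-(7-methoxy-2-oxo-2H-chromen-6-yl)-4-methylcyclohex-3-ene-1-carbaldehyde
Conditions: 2,4,6-tris(4-methoxyphenyl)pyrylium tetrafluoroborate (2 mol %), 2,6-di-tert-butyl-4-methylpyridine (5 mol %), CH2Cl2 (0.01 M), 455 nm LEDs, −20 °C, Ar
Reagents that add atoms: none
Why: Proposed new method: the excited pyrylium salt oxidises the styrene/enol ether π-system of 8 to a radical cation in which the enol ether β-carbon and the styrene terminus, held together by the ring in the only reachable boat (bicyclo[2.2.2]octane-like) array, bond and the allylic C–O bond then breaks to give the aldehyde and the ring alkene, the harder-to-oxidise product radical cation passing its hole to the next molecule of 8 or taking the electron back from the reduced catalyst; the closest known reactions are the thermal Claisen ring contraction of 2-alkenyl-3,4-dihydro-2H-pyrans to cyclohex-3-ene-1-carbaldehydes and photoredox radical-cation Diels–Alder and vinylcyclobutane rearrangements of electron-rich styrenes; C1 is set by suprafacial 1,3-transfer of chirality from the linalool-derived C–O centre with the E-aryl group on the outside of the boat (a Z-styrene would have to place the aryl group under the ring), and the formyl-bearing centre forms cis and is re-set in step 7.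

**Step 7**
Reactants: 9 (1S,2R)-2-(7-methoxy-2-oxo-2H-chromen-6-yl)-4-methylcyclohex-3-ene-1-carbaldehyde
Product: 11 (1S,2S)-2-(7-methoxy-2-oxo-2H-chromen-6-yl)-1,4-dimethylcyclohex-3-ene-1-carbaldehyde, via potassium enolate 10 (not isolated)
Conditions: KN(SiMe3)2 (1.05 equiv), THF, −78 °C; MeI (3 equiv), −78 → −20 °C
Reagents that add atoms: iodomethane, CI
Why: Enolate alkylation: in the planar enolate 10 the neighbouring aryl group sits pseudoaxial to avoid allylic strain, so iodomethane enters from the opposite face and the quaternary centre (C6 of the target) forms with methyl trans and formyl cis to the aryl group, controlled by C1.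

**Step 8**
Reactants: 11 (1S,2S)-2-(7-methoxy-2-oxo-2H-chromen-6-yl)-1,4-dimethylcyclohex-3-ene-1-carbaldehyde
Product: 12 6-[(1R,6R)-6-ethenyl-3,6-dimethylcyclohex-2-en-1-yl]-7-methoxy-2H-chromen-2-one
Conditions: Ph3PCH3Br (1.3 equiv), KOtBu (1.25 equiv), THF, 0 °C; then 11, −78 → 0 °C
Reagents that add atoms: methyltriphenylphosphonium bromide, C[P+](c1ccccc1)(c1ccccc1)c1ccccc1.[Br-]
Why: Wittig methylenation of the non-enolisable neopentyl aldehyde, which is much more electrophilic than the coumarin lactone; no stereocentre is touched (the descriptors at C1 and C6 change only through CIP priorities).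

**Step 9**
Reactants: 13 7-hydroxy-2H-chromen-2-one (umbelliferone)
Product: 14 7-hydroxy-8-iodo-2H-chromen-2-one
Conditions: I2 (1.0 equiv), KI, aq NH3 (20%), 0 °C → rt
Reagents that add atoms: iodine, II
Why: Electrophilic aromatic iodination of the phenoxide, which under these conditions goes ortho to the 7-oxygen at C8.

**Step 10**
Reactants: 14 7-hydroxy-8-iodo-2H-chromen-2-one
Product: 15 8-iodo-7-methoxy-2H-chromen-2-one
Conditions: MeI, K2CO3, acetone, reflux
Reagents that add atoms: iodomethane, CI
Why: Williamson O-methylation of the phenol.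

**Step 11**
Reactants: 12 6-[(1R,6R)-6-ethenyl-3,6-dimethylcyclohex-2-en-1-yl]-7-methoxy-2H-chromen-2-one; 15 8-iodo-7-methoxy-2H-chromen-2-one
Product: 16 7-methoxy-6-{(1R,6R)-6-[(E)-2-(7-methoxy-2-oxo-2H-chromen-8-yl)ethenyl]-3,6-dimethylcyclohex-2-en-1-yl}-2H-chromen-2-one (CNP0287121.3)
Conditions: Pd(OAc)2 (10 mol %), nBu4NCl, K2CO3, DMF, 85 °C
Reagents that add atoms: none
Why: Mizoroki–Heck reaction under ligand-free phase-transfer (Jeffery) conditions: Ar–Pd–I adds to the terminal vinyl carbon and, because the allylic carbon is quaternary, β-hydride elimination gives only the E-styrene; both stereocentres are remote and retained.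

**Compound list**
1 | (R)-(−)-linalool, (3R)-3,7-dimethylocta-1,6-dien-3-ol | C=C[C@](C)(O)CCC=C(C)C | starting material
2 | (4R)-4-hydroxy-4-methylhex-5-enal | C=C[C@](C)(O)CCC=O | intermediate
3 | (5R)-5-ethenyl-5-methyloxolan-2-ol | C=C[C@@]1(C)CCC(O)O1 | intermediate
4 | (3R)-3-methylhept-1-en-6-yn-3-ol | C=C[C@](C)(O)CCC#C | intermediate
5 | (2R)-2-ethenyl-2-methyl-3,4-dihydro-2H-pyran | C=C[C@@]1(C)CCC=CO1 | intermediate
6 | 5-bromo-2-hydroxy-4-methoxybenzaldehyde | COc1cc(O)c(C=O)cc1Br | starting material
7 | 6-bromo-7-methoxy-2H-chromen-2-one | COc1cc2oc(=O)ccc2cc1Br | intermediate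
8 | 7-methoxy-6-{(E)-2-[(2R)-2-methyl-3,4-dihydro-2H-pyran-2-yl]ethenyl}-2H-chromen-2-one | COc1cc2oc(=O)ccc2cc1/C=C/[C@@]1(C)CCC=CO1 | intermediate
9 | (1S,2R)-2-(7-methoxy-2-oxo-2H-chromen-6-yl)-4-methylcyclohex-3-ene-1-carbaldehyde | O=C[C@H]1CCC(C)=C[C@H]1c1cc2ccc(=O)oc2cc1OC | intermediate
10 | potassium [(2R)-2-(7-methoxy-2-oxo-2H-chromen-6-yl)-4-methylcyclohex-3-en-1-ylidene]methanolate | [K+].[O-]C=C1CCC(C)=C[C@H]1c1cc2ccc(=O)oc2cc1OC | intermediate
11 | (1S,2S)-2-(7-methoxy-2-oxo-2H-chromen-6-yl)-1,4-dimethylcyclohex-3-ene-1-carbaldehyde | O=C[C@@]1(C)CCC(C)=C[C@H]1c1cc2ccc(=O)oc2cc1OC | intermediate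
12 | 6-[(1R,6R)-6-ethenyl-3,6-dimethylcyclohex-2-en-1-yl]-7-methoxy-2H-chromen-2-one | C=C[C@@]1(C)CCC(C)=C[C@H]1c1cc2ccc(=O)oc2cc1OC | intermediate
13 | 7-hydroxy-2H-chromen-2-one (umbelliferone) | Oc1ccc2ccc(=O)oc2c1 | starting material
14 | 7-hydroxy-8-iodo-2H-chromen-2-one | Oc1ccc2ccc(=O)oc2c1I | intermediate
15 | 8-iodo-7-methoxy-2H-chromen-2-one | COc1ccc2ccc(=O)oc2c1I | intermediate
16 | 7-methoxy-6-{(1R,6R)-6-[(E)-2-(7-methoxy-2-oxo-2H-chromen-8-yl)ethenyl]-3,6-dimethylcyclohex-2-en-1-yl}-2H-chromen-2-one | COc1cc2oc(=O)ccc2cc1[C@@H]1C=C(C)CC[C@]1(C)/C=C/c1c(OC)ccc2ccc(=O)oc12 | target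

**Step count**
Total: 11 steps. Longest linear sequence: 8 steps (1 → 16 through steps 1, 2, 3, 5, 6, 7, 8, 11).

**Three steps most likely to fail**

Step 6 (the proposed new reaction). The radical cation may fragment at the tertiary allylic C–O bond, scramble the styrene geometry or stop at a cyclobutane. The fallback is the known thermal Claisen ring contraction of 2-alkenyl-3,4-dihydro-2H-pyrans: 8 is heated in degassed o-xylene with a little N,N-diethylaniline as acid scavenger in a sealed tube at 200–220 °C (or passed through a heated flow coil). This goes through the same boat transition state and gives the same cis aldehyde. The fallback sets out from 8 and comes back to the route at 9; it makes no new compound (F0).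

Step 3. The tertiary enynol may give enyne cycloisomerisation or exo attack instead of the endo enol ether. The fallback builds the enol ether by carbonyl chemistry and sets out from lactol 3. The ylide from (methoxymethyl)triphenylphosphonium chloride and KN(SiMe3)2 (THF, 0 °C) gives the enol ether (3R)-7-methoxy-3-methylhepta-1,6-dien-3-ol F1. Pyridinium p-toluenesulfonate (CH2Cl2, rt) closes it to the cyclic acetal (6R)-6-ethenyl-2-methoxy-6-methyloxane F2. TMSOTf/Et3N (CH2Cl2, 0 °C) then eliminates the methoxy group, and the fallback comes back to the route at 5.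

Step 5. Ar–Pd–Br may attack the enol ether, or β-alkoxide elimination may open the ring; 5 is also volatile. The fallback puts the aryl group on before the enol ether exists and sets out from lactol 3 and bromide 7. A Heck reaction under the step 5 conditions gives the aryl lactol 6-{(E)-2-[(2R)-5-hydroxy-2-methyloxolan-2-yl]ethenyl}-7-methoxy-2H-chromen-2-one F3. Ohira–Bestmann homologation as in step 2 gives the alkynol 6-[(1E,3R)-3-hydroxy-3-methylhept-1-en-6-yn-1-yl]-7-methoxy-2H-chromen-2-one F4. Cycloisomerisation as in step 3 then brings the fallback back to the route at 8.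

**Further compounds**
F0 | step 6 | none | none
F1 | step 3 | (3R)-7-methoxy-3-methylhepta-1,6-dien-3-ol | C=C[C@](C)(O)CCC=COC
F2 | step 3 | (6R)-6-ethenyl-2-methoxy-6-methyloxane | C=C[C@@]1(C)CCCC(OC)O1
F3 | step 5 | 6-{(E)-2-[(2R)-5-hydroxy-2-methyloxolan-2-yl]ethenyl}-7-methoxy-2H-chromen-2-one | COc1cc2oc(=O)ccc2cc1/C=C/[C@@]1(C)CCC(O)O1
F4 | step 5 | 6-[(1E,3R)-3-hydroxy-3-methylhept-1-en-6-yn-1-yl]-7-methoxy-2H-chromen-2-one | COc1cc2oc(=O)ccc2cc1/C=C/[C@](C)(O)CCC#C
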